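The route rests on disconnecting the dimethylpyran ring fused to ring B at its O–CMe2 bond and annulating it onto the 2'-hydroxyisoflavone 13. The key step exploits O-2', the only free phenol, whose single open ortho carbon is C-3' (C-1' carries ring C): phenylboronic acid tethers prenal to O-2' in a temporary dioxaborin ring, forcing C–C bond formation at C-3'; expulsion of boron gives an ortho-quinone methide that closes the pyran by oxa-6π electrocyclization, forming O–CMe2. The step also caps O-2', so reduction and deoxygenation need no protecting group there. Ring A's prenyl comes from a para-Claisen rearrangement; C-3 is set by transfer hydrogenation with dynamic kinetic resolution.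

Key step: step 8

Assumption: compounds 1, 3, 10 and 14 are taken as commercially available, and the (R,R)-TsDPEN ligand is assumed, by analogy with simple aryl ketones, to deliver the 4R alcohol (the mirror-image catalyst would be used if the opposite sense were found).

Step 1
Reactants: 1 1-(2,4-dihydroxy-6-methoxyphenyl)ethanone
Product: 2 1-[2-hydroxy-6-methoxy-4-(triisopropylsilyloxy)phenyl]ethanone
Conditions: TIPSCl (1.05 equiv), imidazole, DMF, 0 °C to rt
Reagents that add atoms: triisopropylsilyl chloride, CC(C)[Si](Cl)(C(C)C)C(C)C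
Why: The 4-hydroxyl is para to the acetyl group and not hydrogen-bonded, whereas the 2-hydroxyl is chelated to the carbonyl, so chemoselective O-silylation should occur at O-4 only.

Step 2
Reactants: 2 1-[2-hydroxy-6-methoxy-4-(triisopropylsilyloxy)phenyl]ethanone; 3 3-methylbut-2-en-1-ol
Product: 4 1-[2-methoxy-6-(3-methylbut-2-enyloxy)-4-(triisopropylsilyloxy)phenyl]ethanone
Conditions: PPh3, DIAD, THF, 0 °C to rt
Reagents that add atoms: none
Why: Mitsunobu etherification alkylates the remaining chelated phenol at the primary carbon of the allylic alcohol under neutral conditions that spare the aryl silyl ether, giving the unrearranged prenyl ether.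

Step 3
Reactants: 4 1-[2-methoxy-6-(3-methylbut-2-enyloxy)-4-(triisopropylsilyloxy)phenyl]ethanone
Product: 7 1-[6-hydroxy-2-methoxy-3-(3-methylbut-2-enyl)-4-(triisopropylsilyloxy)phenyl]ethanone, via ortho-dienone 5 (not isolated), via para-dienone 6 (not isolated)
Conditions: PhNEt2, 200 °C, sealed tube
Reagents that add atoms: none
Why: Aromatic Claisen rearrangement ([3,3]) to the open ortho carbon C-5 gives dienone 5, a Cope shift ([3,3]) carries the allyl unit on to the para carbon C-3 between OMe and OTIPS to give 6, and tautomerization restores the arene (para-Claisen sequence), so the prenyl group is placed para to the oxygen that becomes O-1 of the chroman.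

Step 4
Reactants: 7 1-[6-hydroxy-2-methoxy-3-(3-methylbut-2-enyl)-4-(triisopropylsilyloxy)phenyl]ethanone
Product: 9 3-iodo-5-methoxy-6-(3-methylbut-2-enyl)-7-(triisopropylsilyloxy)-4H-chromen-4-one, via enaminone 8 (not isolated)
Conditions: DMF-DMA, toluene, 95 °C; concentrate; then I2, CHCl3, rt
Reagents that add atoms: N,N-dimethylformamide dimethyl acetal, COC(OC)N(C)C; iodine, II
Why: Condensation of the methyl ketone with the amide acetal gives enaminone 8, iodine then attacks its nucleophilic α-carbon, the phenol closes onto the iminium carbon and dimethylamine is lost (iodine-mediated enaminone cyclization to a 3-iodochromone), and the enaminone should react far faster than the trisubstituted alkene.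

Step 5
Reactants: 10 4-bromobenzene-1,3-diol
Product: 11 2-bromo-5-(triisopropylsilyloxy)phenol
Conditions: TIPSCl (1.0 equiv), imidazole, CH2Cl2, −20 to 0 °C
Reagents that add atoms: triisopropylsilyl chloride, CC(C)[Si](Cl)(C(C)C)C(C)C
Why: The hydroxyl para to bromine is the less hindered one and is not engaged by the ortho halogen, so one equivalent of the bulky silyl chloride should silylate it selectively (regioselective O-silylation).

Step 6
Reactants: 11 2-bromo-5-(triisopropylsilyloxy)phenol
Product: 12 2-(4,4,5,5-tetramethyl-1,3,2-dioxaborolan-2-yl)-5-(triisopropylsilyloxy)phenol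
Conditions: B2pin2, Pd(dppf)Cl2 (3 mol %), KOAc, dioxane, 85 °C
Reagents that add atoms: bis(pinacolato)diboron, CC1(C)OB(OC1(C)C)B1OC(C)(C)C(C)(C)O1
Why: Miyaura borylation of the aryl bromide, which tolerates a free ortho phenol with acetate as the base.

Step 7
Reactants: 9 3-iodo-5-methoxy-6-(3-methylbut-2-enyl)-7-(triisopropylsilyloxy)-4H-chromen-4-one; 12 2-(4,4,5,5-tetramethyl-1,3,2-dioxaborolan-2-yl)-5-(triisopropylsilyloxy)phenol
Product: 13 3-[2-hydroxy-4-(triisopropylsilyloxy)phenyl]-5-methoxy-6-(3-methylbut-2-enyl)-7-(triisopropylsilyloxy)-4H-chromen-4-one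
Conditions: Pd(dppf)Cl2 (5 mol %), Na2CO3, DME/H2O, 70 °C
Reagents that add atoms: none
Why: Suzuki–Miyaura coupling of a 3-iodochromone with an arylboronate is the standard convergent isoflavone synthesis, and the mild carbonate base should spare the chromone ring and the silyl ethers.

Step 8
Reactants: 13 3-[2-hydroxy-4-(triisopropylsilyloxy)phenyl]-5-methoxy-6-(3-methylbut-2-enyl)-7-(triisopropylsilyloxy)-4H-chromen-4-one; 14 3-methylbut-2-enal
Product: 17 3-[2,2-dimethyl-5-(triisopropylsilyloxy)-2H-chromen-8-yl]-5-methoxy-6-(3-methylbut-2-enyl)-7-(triisopropylsilyloxy)-4H-chromen-4-one, via benzodioxaborin 15 (not isolated), via ortho-quinone methide 16 (not isolated)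
Conditions: PhB(OH)2 (1.2 equiv), AcOH (0.5 equiv), toluene, reflux, Dean–Stark
Reagents that add atoms: none
Why: The boronic acid esterifies O-2' and binds the aldehyde, so that the aldehyde carbon is delivered through a six-membered transition state to the ortho carbon C-3' and dioxaborin 15 results; on heating with acid, 15 expels phenylboronic acid to give ortho-quinone methide 16, whose 1-oxatriene (O=C2'–C3'=CH–CH=CMe2) closes thermally and forms the O–CMe2 bond. The closest known reaction type is the phenylboronic acid-mediated ortho-specific condensation of phenols with α,β-unsaturated aldehydes to 2H-chromenes. The pyran ring is closed by a disrotatory oxa-6π electrocyclization, not by polar attack of oxygen on an alkene. No stereocenter is created in 17, since the carbinol carbon of 15 becomes sp2 on fragmentation. The step needs reaction on ring B only and at C-3' only: ring A has no free hydroxyl (O-7 is silylated), C-1' is blocked by ring C, and the boron tether rules out the para carbon C-5'. The chromone, the prenyl group and the aryl silyl ethers should tolerate weak acid in hot toluene.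

Step 9
Reactants: 17 3-[2,2-dimethyl-5-(triisopropylsilyloxy)-2H-chromen-8-yl]-5-methoxy-6-(3-methylbut-2-enyl)-7-(triisopropylsilyloxy)-4H-chromen-4-one
Product: 19 (3R,4R)-3-[2,2-dimethyl-5-(triisopropylsilyloxy)-2H-chromen-8-yl]-5-methoxy-6-(3-methylbut-2-enyl)-7-(triisopropylsilyloxy)chroman-4-ol, via isoflavanone 18 (not isolated)
Conditions: RuCl(p-cymene)[(R,R)-TsDPEN] (3 mol %), HCO2H/Et3N (5:2), EtOAc, 40 °C
Reagents that add atoms: none
Why: Noyori–Ikariya asymmetric transfer hydrogenation: the ruthenium hydride first reduces the chromone C2=C3 bond to isoflavanone 18, whose C-3 epimerizes quickly in the amine buffer, and the ketone of the faster-reacting epimer is then reduced with hydride delivery anti to the 3-aryl group, so that the ligand should set C-4 as R (CH/π model) and the dynamic kinetic resolution should set C-3 as R (cis alcohol), while the prenyl and chromene alkenes are left untouched.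

Step 10
Reactants: 19 (3R,4R)-3-[2,2-dimethyl-5-(triisopropylsilyloxy)-2H-chromen-8-yl]-5-methoxy-6-(3-methylbut-2-enyl)-7-(triisopropylsilyloxy)chroman-4-ol
Product: 20 (3R)-3-[2,2-dimethyl-5-(triisopropylsilyloxy)-2H-chromen-8-yl]-5-methoxy-6-(3-methylbut-2-enyl)-7-(triisopropylsilyloxy)chromane
Conditions: Et3SiH (5 equiv), TFA (1.5 equiv), CH2Cl2, −78 to −40 °C
Reagents that add atoms: none
Why: Ionic hydrogenation: the 4-hydroxyl ionizes readily to a benzylic cation stabilized by O-1, the 5-methoxy and the 7-silyloxy groups and is captured by hydride from the silane, and low temperature with little acid should leave C-3, the chromene and the prenyl alkene untouched.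

Step 11
Reactants: 20 (3R)-3-[2,2-dimethyl-5-(triisopropylsilyloxy)-2H-chromen-8-yl]-5-methoxy-6-(3-methylbut-2-enyl)-7-(triisopropylsilyloxy)chromane
Product: 21 (3R)-3-(5-hydroxy-2,2-dimethyl-2H-chromen-8-yl)-5-methoxy-6-(3-methylbut-2-enyl)chroman-7-ol
Conditions: TBAF (2.5 equiv), AcOH (2.5 equiv), THF, 0 °C
Reagents that add atoms: none
Why: Fluoride cleaves both aryl silyl ethers (desilylation), and the acetic acid buffer keeps the medium near neutral so that the ortho-prenylphenol and the chromene meet neither strong acid nor strong base.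

Compound list

1 | 1-(2,4-dihydroxy-6-methoxyphenyl)ethanone | CC(=O)c1c(O)cc(O)cc1OC | starting material
2 | 1-[2-hydroxy-6-methoxy-4-(triisopropylsilyloxy)phenyl]ethanone | CC(=O)c1c(O)cc(O[Si](C(C)C)(C(C)C)C(C)C)cc1OC | intermediate
3 | 3-methylbut-2-en-1-ol | CC(C)=CCO | starting material
4 | 1-[2-methoxy-6-(3-methylbut-2-enyloxy)-4-(triisopropylsilyloxy)phenyl]ethanone | CC(=O)c1c(OCC=C(C)C)cc(O[Si](C(C)C)(C(C)C)C(C)C)cc1OC | intermediate
5 | ortho-dienone, racemic 2-acetyl-3-methoxy-6-(2-methylbut-3-en-2-yl)-5-(triisopropylsilyloxy)cyclohexa-2,4-dien-1-one | CC(=O)C1=C(OC)C=C(O[Si](C(C)C)(C(C)C)C(C)C)C(C(C)(C)C=C)C1=O | intermediate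
6 | para-dienone, racemic 2-acetyl-3-methoxy-4-(3-methylbut-2-enyl)-5-(triisopropylsilyloxy)cyclohexa-2,5-dien-1-one | CC(=O)C1=C(OC)C(CC=C(C)C)C(O[Si](C(C)C)(C(C)C)C(C)C)=CC1=O | intermediate
7 | 1-[6-hydroxy-2-methoxy-3-(3-methylbut-2-enyl)-4-(triisopropylsilyloxy)phenyl]ethanone | CC(=O)c1c(O)cc(O[Si](C(C)C)(C(C)C)C(C)C)c(CC=C(C)C)c1OC | intermediate
8 | enaminone, (E)-3-(dimethylamino)-1-[6-hydroxy-2-methoxy-3-(3-methylbut-2-enyl)-4-(triisopropylsilyloxy)phenyl]prop-2-en-1-one | CN(C)/C=C/C(=O)c1c(O)cc(O[Si](C(C)C)(C(C)C)C(C)C)c(CC=C(C)C)c1OC | intermediate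
9 | 3-iodo-5-methoxy-6-(3-methylbut-2-enyl)-7-(triisopropylsilyloxy)-4H-chromen-4-one | COc1c(CC=C(C)C)c(O[Si](C(C)C)(C(C)C)C(C)C)cc2occ(I)c(=O)c12 | intermediate
10 | 4-bromobenzene-1,3-diol | Oc1ccc(Br)c(O)c1 | starting material
11 | 2-bromo-5-(triisopropylsilyloxy)phenol | Oc1cc(O[Si](C(C)C)(C(C)C)C(C)C)ccc1Br | intermediate
12 | 2-(4,4,5,5-tetramethyl-1,3,2-dioxaborolan-2-yl)-5-(triisopropylsilyloxy)phenol | Oc1cc(O[Si](C(C)C)(C(C)C)C(C)C)ccc1B1OC(C)(C)C(C)(C)O1 | intermediate
13 | 3-[2-hydroxy-4-(triisopropylsilyloxy)phenyl]-5-methoxy-6-(3-methylbut-2-enyl)-7-(triisopropylsilyloxy)-4H-chromen-4-one | COc1c(CC=C(C)C)c(O[Si](C(C)C)(C(C)C)C(C)C)cc2occ(-c3ccc(O[Si](C(C)C)(C(C)C)C(C)C)cc3O)c(=O)c12 | intermediate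
14 | 3-methylbut-2-enal | CC(C)=CC=O | starting material
15 | benzodioxaborin, 3-[4-(2-methylprop-1-enyl)-2-phenyl-5-(triisopropylsilyloxy)-4H-1,3,2-benzodioxaborinin-8-yl]-5-methoxy-6-(3-methylbut-2-enyl)-7-(triisopropylsilyloxy)-4H-chromen-4-one (racemic at the carbinol carbon) | COc1c(CC=C(C)C)c(O[Si](C(C)C)(C(C)C)C(C)C)cc2occ(-c3ccc(O[Si](C(C)C)(C(C)C)C(C)C)c4c3OB(c3ccccc3)OC4C=C(C)C)c(=O)c12 | intermediate
16 | ortho-quinone methide, 3-[5-(3-methylbut-2-enylidene)-6-oxo-4-(triisopropylsilyloxy)cyclohexa-1,3-dien-1-yl]-5-methoxy-6-(3-methylbut-2-enyl)-7-(triisopropylsilyloxy)-4H-chromen-4-one | COc1c(CC=C(C)C)c(O[Si](C(C)C)(C(C)C)C(C)C)cc2occ(C3=CC=C(O[Si](C(C)C)(C(C)C)C(C)C)C(=CC=C(C)C)C3=O)c(=O)c12 | intermediate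
17 | 3-[2,2-dimethyl-5-(triisopropylsilyloxy)-2H-chromen-8-yl]-5-methoxy-6-(3-methylbut-2-enyl)-7-(triisopropylsilyloxy)-4H-chromen-4-one | COc1c(CC=C(C)C)c(O[Si](C(C)C)(C(C)C)C(C)C)cc2occ(-c3ccc(O[Si](C(C)C)(C(C)C)C(C)C)c4c3OC(C)(C)C=C4)c(=O)c12 | intermediate
18 | isoflavanone, racemic 3-[2,2-dimethyl-5-(triisopropylsilyloxy)-2H-chromen-8-yl]-5-methoxy-6-(3-methylbut-2-enyl)-7-(triisopropylsilyloxy)chroman-4-one | COc1c(CC=C(C)C)c(O[Si](C(C)C)(C(C)C)C(C)C)cc2OCC(c3ccc(O[Si](C(C)C)(C(C)C)C(C)C)c4c3OC(C)(C)C=C4)C(=O)c12 | intermediate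
19 | (3R,4R)-3-[2,2-dimethyl-5-(triisopropylsilyloxy)-2H-chromen-8-yl]-5-methoxy-6-(3-methylbut-2-enyl)-7-(triisopropylsilyloxy)chroman-4-ol (cis) | COc1c(CC=C(C)C)c(O[Si](C(C)C)(C(C)C)C(C)C)cc2c1[C@H](O)[C@H](c1ccc(O[Si](C(C)C)(C(C)C)C(C)C)c3c1OC(C)(C)C=C3)CO2 | intermediate
20 | (3R)-3-[2,2-dimethyl-5-(triisopropylsilyloxy)-2H-chromen-8-yl]-5-methoxy-6-(3-methylbut-2-enyl)-7-(triisopropylsilyloxy)chromane | COc1c(CC=C(C)C)c(O[Si](C(C)C)(C(C)C)C(C)C)cc2c1C[C@H](c1ccc(O[Si](C(C)C)(C(C)C)C(C)C)c3c1OC(C)(C)C=C3)CO2 | intermediate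
21 | (3R)-3-(5-hydroxy-2,2-dimethyl-2H-chromen-8-yl)-5-methoxy-6-(3-methylbut-2-enyl)chroman-7-ol (CNP0119857.1) | COc1c(CC=C(C)C)c(O)cc2c1C[C@H](c1ccc(O)c3c1OC(C)(C)C=C3)CO2 | target

Total step count: 11. Longest linear sequence: 9 steps (steps 1 to 4 and 7 to 11, from compound 1).

Steps most likely to fail

1. Step 8. C–C bond formation at C-3', which is flanked by the boron-bound oxygen and the bulky 4'-silyloxy group, may be too slow, so that the aldehyde self-condenses and 13 is returned. The fallback sets out from 13 and comes back at 17. O-Alkylation of 13 with 2-methylbut-3-yn-2-yl trifluoroacetate (CuCl2 cat., DBU, MeCN, 0 °C) should give the aryl 1,1-dimethylpropargyl ether F1. Heating F1 in PhNEt2 at 180 °C should then give 17 by aromatic propargyl Claisen rearrangement to C-3', 1,5-hydrogen shift and oxa-6π electrocyclization.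

2. Step 10. The C-4 cation may lose H-3 to give an isoflav-3-ene, whose re-reduction would erode the configuration at C-3, and the acid may protonate the chromene alkene. The fallback sets out from 19 and comes back at 20 by radical Barton–McCombie deoxygenation, which avoids a cation. 1,1'-Thiocarbonyldiimidazole with DMAP in CH2Cl2 should give the O-(imidazol-1-ylthiocarbonyl) derivative F2, and Bu3SnH with AIBN in toluene at 80 °C should then give 20.

3. Step 9. Reduction of the ketone, which is hindered by the peri 5-methoxy group and the ortho-substituted 3-aryl group, may stall at 18 or proceed with poor facial selectivity. The fallback sets out from 17 and comes back at 20, using resolution in place of asymmetric catalysis. NaBH4 in THF/EtOH should reduce 17 to the racemic isoflavan-4-ol F3 (a mixture of diastereomers). Ionic hydrogenation under the conditions of step 10 should give the racemic isoflavan F4, and preparative chromatography on a chiral stationary phase should separate the (3R)-enantiomer 20.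

Further compounds

F1 | step 8 | 3-[2-(2-methylbut-3-yn-2-yloxy)-4-(triisopropylsilyloxy)phenyl]-5-methoxy-6-(3-methylbut-2-enyl)-7-(triisopropylsilyloxy)-4H-chromen-4-one | COc1c(CC=C(C)C)c(O[Si](C(C)C)(C(C)C)C(C)C)cc2occ(-c3ccc(O[Si](C(C)C)(C(C)C)C(C)C)cc3OC(C)(C)C#C)c(=O)c12
F2 | step 10 | O-[(3R,4R)-3-[2,2-dimethyl-5-(triisopropylsilyloxy)-2H-chromen-8-yl]-5-methoxy-6-(3-methylbut-2-enyl)-7-(triisopropylsilyloxy)chroman-4-yl] 1H-imidazole-1-carbothioate | COc1c(CC=C(C)C)c(O[Si](C(C)C)(C(C)C)C(C)C)cc2c1[C@H](OC(=S)n1ccnc1)[C@H](c1ccc(O[Si](C(C)C)(C(C)C)C(C)C)c3c1OC(C)(C)C=C3)CO2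
F3 | step 9 | racemic 3-[2,2-dimethyl-5-(triisopropylsilyloxy)-2H-chromen-8-yl]-5-methoxy-6-(3-methylbut-2-enyl)-7-(triisopropylsilyloxy)chroman-4-ol (mixture of diastereomers) | COc1c(CC=C(C)C)c(O[Si](C(C)C)(C(C)C)C(C)C)cc2c1C(O)C(c1ccc(O[Si](C(C)C)(C(C)C)C(C)C)c3c1OC(C)(C)C=C3)CO2
F4 | step 9 | racemic 3-[2,2-dimethyl-5-(triisopropylsilyloxy)-2H-chromen-8-yl]-5-methoxy-6-(3-methylbut-2-enyl)-7-(triisopropylsilyloxy)chromane | COc1c(CC=C(C)C)c(O[Si](C(C)C)(C(C)C)C(C)C)cc2c1CC(c1ccc(O[Si](C(C)C)(C(C)C)C(C)C)c3c1OC(C)(C)C=C3)CO2
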